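Time is the first setting I can turn.

- zeta: G 0.50 mM; Z 0.094 mM (held); run made earlier
- flask: G 1.0 mM; Z 0.094 mM (held); time 6.0 min



zeta run (percent of the G charged)

| time / s | Q / % | E / % |
|---|---|---|
| 25.0 | 8 | 1 |
| 50.0 | 17 | 0 |
| 80.0 | 23 | 0 |
| 120 | 37 | 0 |

(scatter of a reading: 2 percentage points)



- as a solid, counted per litre of solution: G
- at the start none of G is in solution
- at the start none of Z is in solution
- E is what G becomes in solution
- E means what is dissolved; the solid is not counted in it



* how much Q there is at 6.0 min, in percent of the G charged
* concentration of E in solution at 6.0 min, in percent of saturation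



In the zeta run, Q rises on a straight line with no lag. Its last reading, 37% of 0.50 mM at 120 s, gives 0.0925 mM/min, with the scatter of 2 percentage points on that reading. I carry this delivery rate, the rise of [Q] per minute while solid G stands; I take it as zero order in the charge, a bet that one loading cannot test.

By hand, each setting does this to Q:

| Moved from the zeta run | Q, percent of the G charged |
|---|---|
| nothing | 37% |
| G alone | 18.5% |
| time alone | 111% |
| both | 55.5% |

More G leaves [Q] as it is and lowers the percentage. More time raises it, but the time-alone row stands above the whole charge, so the zeta line must bend before 6.0 min. Joining the two ends for the flask, the early line meets the ceiling of its charge at 10.8 min, later than the asked time, so I stay on the line. E reads 1% at most, within the scatter, but the readings give no saturation value, so I put no figure on [E] as a percent of saturation.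

The forecast says 60% and 80%, leaning to the reading that “Sparingly soluble G keeps E near saturation”. The flask gives 54.7% of Q, with [E] at 0.377% of saturation.

    G ⇌ E, rate k1*(cs1 - [E]) while solid is left; crystals form when [E] > cs1 (solubility = 0.430 mM, k = 0.00470 /s)
    E + X → Q (k = 15000 /M/s)
    2 E → L (k = 2600 /M/s)
    Z ⇌ X, rate k4*(csat - [X]) (kL = 0.170 /s)
    Q ⇌ D (K = 0.330, k = 0.0170 /s)

At 6.00 min the flask still holds 27.5% of its charge as G. Over 6.0 min, 0.0925 mM/min gives 55.5% for this flask. In a neighbour flask with 2.5 mM of G, held for the same time, it gives 22.2%, and that flask holds 21.9% of Q.

The earlier runs and the new flask are calculated for an exercise, and the scatter is random.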